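**Retrosynthetic overview**
- The C4 formyl group on ring A is put in last by ortho-formylation of the ring A phenol of the des-formyl tetracycle.
- The 2,2-dimethylpyranone (ring D) is cut at its aryl–carbonyl bond (C8–C=O) and its O–C(CH3)2 bond (on the C7 oxygen), leading back to a 3,6,7-trihydroxy depsidone and 3-methylbut-2-enoic acid. The strategy rests on one feature: ring B has a single aromatic C–H, at C8, flanked by the C7 hydroxyl and the C9 methyl, exactly where ring D is fused.
- The seven-membered dioxepinone (ring C) is cut at the C5a–O5 aryl ether bond, giving an ortho-bromoaryl ester of 2-hydroxy-4-methoxy-6-methylbenzoic acid; the ester comes from that acid (from methyl orsellinate) and 2-bromo-3,4-dimethoxy-6-methylphenol (from 3,4-dimethoxytoluene).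
- Order of ring formation: rings A and B are bought as arenes, ring C is closed by copper etherification, ring D by the acylation/oxa-Michael annulation.

Key step: step 9

Remark: positions are numbered as in 11H-dibenzo[b,e][1,4]dioxepin-11-one (ring A: C1–C4, C4a, C11a; O5; ring B: C5a, C6–C9, C9a; O10; lactone carbonyl C11). By this numbering the hydroxyls of the key-step precursor sit at C3, C6 and C7. The target has no stereocenter, so no configuration has to be set.

**Step 1**
Reactants: 1 3,4-dimethoxytoluene
Product: 3 4,5-dimethoxy-2-methylbenzaldehyde, via chloro(methoxy)methyl arene 2 (not isolated)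
Conditions: Cl2CHOMe, TiCl4, CH2Cl2, 0 °C to rt; then ice-water
Reagents that add atoms: dichloromethyl methyl ether, COC(Cl)Cl (formyl carbon); water, O (formyl oxygen)
Why: Rieche formylation, in which the electrophile attacks the ring carbon para to one methoxy group and ortho to the methyl group (the most activated unhindered position) and the chloro ether 2 is hydrolysed on work-up.

**Step 2**
Reactants: 3 4,5-dimethoxy-2-methylbenzaldehyde
Product: 5 4,5-dimethoxy-2-methylphenol, via aryl formate 4 (not isolated)
Conditions: mCPBA, CH2Cl2, 0 °C to rt; then K2CO3, MeOH, rt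
Reagents that add atoms: mCPBA, OOC(=O)c1cccc(Cl)c1
Why: Baeyer–Villiger (Dakin-type) oxidation in which the electron-rich aryl group migrates in preference to hydride, followed by mild methanolysis of the formate.

**Step 3**
Reactants: 5 4,5-dimethoxy-2-methylphenol
Product: 6 2-bromo-3,4-dimethoxy-6-methylphenol
Conditions: NBS, anhydrous CH2Cl2, −20 to 0 °C, dark
Reagents that add atoms: N-bromosuccinimide, O=C1CCC(=O)N1Br
Why: Electrophilic aromatic bromination directed by the free phenol to its only open ortho position, which is also ortho to a methoxy group, while the other ring C–H is meta to the hydroxyl.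

**Step 4**
Reactants: 7 methyl orsellinate (methyl 2,4-dihydroxy-6-methylbenzoate)
Product: 8 methyl 2-hydroxy-4-methoxy-6-methylbenzoate
Conditions: MeI (1.1 equiv), K2CO3, acetone, rt to 50 °C
Reagents that add atoms: iodomethane, CI
Why: Williamson etherification that is selective for the 4-hydroxyl because the 2-hydroxyl is held in a hydrogen bond to the ester carbonyl and is less acidic and less nucleophilic.

**Step 5**
Reactants: 8 methyl 2-hydroxy-4-methoxy-6-methylbenzoate
Product: 9 2-hydroxy-4-methoxy-6-methylbenzoic acid
Conditions: KOH, DMSO–H2O, 80 °C; then 1 M HCl, 0 °C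
Reagents that add atoms: potassium hydroxide, [K+].[OH-]
Why: Saponification of a hindered salicylate-type ester under forcing basic conditions, with cold acidification to avoid decarboxylation of the electron-rich acid.

**Step 6**
Reactants: 9 2-hydroxy-4-methoxy-6-methylbenzoic acid; 6 2-bromo-3,4-dimethoxy-6-methylphenol
Product: 11 2-bromo-3,4-dimethoxy-6-methylphenyl 2-hydroxy-4-methoxy-6-methylbenzoate, via mixed trifluoroacetic anhydride 10 (not isolated)
Conditions: (CF3CO)2O, toluene, rt; aq. NaHCO3 work-up
Reagents that add atoms: none
Why: Depside-type esterification by the mixed trifluoroacetic anhydride method, in which the 2,6-disubstituted acid reacts through an unhindered acylium-like mixed anhydride that acylates even a doubly ortho-substituted phenol, and the chelated 2-hydroxyl of the acid is free again after the bicarbonate work-up.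

**Step 7**
Reactants: 11 2-bromo-3,4-dimethoxy-6-methylphenyl 2-hydroxy-4-methoxy-6-methylbenzoate
Product: 12 3,6,7-trimethoxy-1,9-dimethyl-11H-dibenzo[b,e][1,4]dioxepin-11-one
Conditions: CuI, N,N-dimethylglycine, Cs2CO3, 1,4-dioxane (high dilution), 100 °C
Reagents that add atoms: none
Why: Intramolecular Ullmann diaryl ether synthesis, in which the caesium phenoxide of ring A, held next to the C–Br bond by the ester tether, displaces bromide under copper catalysis and closes the seven-membered ring C, the 2,6-disubstituted aryl ester being slow to transesterify.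

**Step 8**
Reactants: 12 3,6,7-trimethoxy-1,9-dimethyl-11H-dibenzo[b,e][1,4]dioxepin-11-one
Product: 13 3,6,7-trihydroxy-1,9-dimethyl-11H-dibenzo[b,e][1,4]dioxepin-11-one
Conditions: BBr3 (excess), CH2Cl2, −78 °C to rt; then H2O; product kept under N2
Reagents that add atoms: none
Why: Lewis acid cleavage of the three aryl methyl ethers by BBr3, conditions under which the aryl lactone is expected to persist.

**Step 9**
Reactants: 13 3,6,7-trihydroxy-1,9-dimethyl-11H-dibenzo[b,e][1,4]dioxepin-11-one; 14 3-methylbut-2-enoic acid
Product: 17 3,6-dihydroxy-1,9-dimethyl depsidone bearing a 2,2-dimethyl-2,3-dihydropyran-4-one ring fused at C7 (ring oxygen) and C8 (ketone carbon), via mixed methanesulfonic anhydride 15 (not isolated), via C8 aryl enone 16 (not isolated)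
Conditions: 14 (1.2 equiv), P2O5 in MeSO3H (1:10 w/w), 60 °C; ice-water quench
Reagents that add atoms: none
Why: P2O5 in MeSO3H converts acid 14 into the mixed anhydride 15 (an acylium equivalent), which acylates C8, the only C–H of ring B, either directly or by esterification of the C7 hydroxyl and Fries shift, to give aryl enone 16. The C7 hydroxyl, the only oxygen ortho to the new ketone, then adds to the β-carbon of the protonated enone in a 6-endo-trig oxa-Michael closure that forms the O–C(CH3)2 bond and ring D. The closest known reaction is the acid-mediated condensation of phenols with 3-methylbut-2-enoic acid to give 2,2-dimethylchroman-4-ones. No stereocenter is formed. The step needs acylation of ring B and not ring A: ring B is a trioxygenated, alkylated arene, while ring A has its hydroxyl para and its ether oxygen ortho to the lactone carbonyl, the pattern of a 7-hydroxychroman-4-one ring, which is the deactivated product of such annulations. Regiochemistry is fixed by the substrate, since C8 is the single open carbon and the C6 hydroxyl cannot reach the enone, so it stays free as in the target.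

**Step 10**
Reactants: 17 des-formyl tetracycle (as named in step 9)
Product: 19 target CNP0271978.0 (the C4 formyl derivative of 17), via aldimine 18 (not isolated)
Conditions: (CH2)6N4, CF3CO2H, 80 °C; then H2O, 60 °C
Reagents that add atoms: hexamethylenetetramine, C1N2CN3CN1CN(C2)C3 (formyl carbon); water, O (formyl oxygen)
Why: Duff reaction (ortho-formylation of a phenol), where ring B has no C–H left and ring A, a 4-acylresorcinol-type ring like that of a 7-hydroxychromanone or 7-hydroxycoumarin, is expected to react at the carbon between the hydroxyl and the ring oxygen (C4) and not at C2, which is shielded by the C1 methyl group; hydrolysis of aldimine 18 (drawn in its simplest N–H form) frees the aldehyde.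

**Compound list**
1 | 3,4-dimethoxytoluene | Cc1ccc(OC)c(OC)c1 | starting material
2 | 1-[chloro(methoxy)methyl]-4,5-dimethoxy-2-methylbenzene (racemic) | COC(Cl)c1cc(OC)c(OC)cc1C | intermediate (not isolated)
3 | 4,5-dimethoxy-2-methylbenzaldehyde | Cc1cc(OC)c(OC)cc1C=O | intermediate
4 | 4,5-dimethoxy-2-methylphenyl formate | Cc1cc(OC)c(OC)cc1OC=O | intermediate (not isolated)
5 | 4,5-dimethoxy-2-methylphenol | Cc1cc(OC)c(OC)cc1O | intermediate
6 | 2-bromo-3,4-dimethoxy-6-methylphenol | Cc1cc(OC)c(OC)c(Br)c1O | intermediate
7 | methyl orsellinate (methyl 2,4-dihydroxy-6-methylbenzoate) | COC(=O)c1c(C)cc(O)cc1O | starting material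
8 | methyl 2-hydroxy-4-methoxy-6-methylbenzoate | COC(=O)c1c(C)cc(OC)cc1O | intermediate
9 | 2-hydroxy-4-methoxy-6-methylbenzoic acid | OC(=O)c1c(C)cc(OC)cc1O | intermediate
10 | 2-hydroxy-4-methoxy-6-methylbenzoic trifluoroacetic anhydride | COc1cc(C)c(C(=O)OC(=O)C(F)(F)F)c(O)c1 | intermediate (not isolated)
11 | 2-bromo-3,4-dimethoxy-6-methylphenyl 2-hydroxy-4-methoxy-6-methylbenzoate | COc1cc(C)c(C(=O)Oc2c(C)cc(OC)c(OC)c2Br)c(O)c1 | intermediate
12 | 3,6,7-trimethoxy-1,9-dimethyl-11H-dibenzo[b,e][1,4]dioxepin-11-one | Cc1cc(OC)cc2c1C(=O)Oc1c(C)cc(OC)c(OC)c1O2 | intermediate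
13 | 3,6,7-trihydroxy-1,9-dimethyl-11H-dibenzo[b,e][1,4]dioxepin-11-one | Cc1cc(O)cc2c1C(=O)Oc1c(C)cc(O)c(O)c1O2 | intermediate
14 | 3-methylbut-2-enoic acid | CC(C)=CC(=O)O | starting material
15 | 3-methylbut-2-enoyl methanesulfonate (mixed anhydride) | CC(C)=CC(=O)OS(C)(=O)=O | intermediate (not isolated)
16 | 3,6,7-trihydroxy-1,9-dimethyl-8-(3-methylbut-2-enoyl)-11H-dibenzo[b,e][1,4]dioxepin-11-one | Cc1cc(O)cc2c1C(=O)Oc1c(C)c(C(=O)C=C(C)C)c(O)c(O)c1O2 | intermediate (not isolated)
17 | des-formyl tetracycle: 3,6-dihydroxy-1,9-dimethyl depsidone with a 2,2-dimethyl-2,3-dihydropyran-4-one ring fused at C7 (O) and C8 (C=O) | Cc1cc(O)cc2c1C(=O)Oc1c(C)c3C(=O)CC(C)(C)Oc3c(O)c1O2 | intermediate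
18 | C4 aldimine of 17 (4-iminomethyl compound, simplest N–H form) | Cc1cc(O)c(C=N)c2c1C(=O)Oc1c(C)c3C(=O)CC(C)(C)Oc3c(O)c1O2 | intermediate (not isolated)
19 | CNP0271978.0 (4-formyl derivative of 17) | Cc1cc(O)c(C=O)c2c1C(=O)Oc1c(C)c3c(c(O)c1O2)OC(C)(C)CC3=O | target

**Step count**
Total: 10 steps. Longest linear sequence: 8 steps (steps 1, 2, 3, 6, 7, 8, 9, 10).

**Steps most likely to fail**

Step 9 (key annulation). What may go wrong: acylation or esterification at the free ring A phenol competing with attack at C8; acid-induced opening of the lactone to an acylium ion and re-closure onto the C6 hydroxyl; oligomerisation of the unsaturated acid. The fallback sets out from trimethyl ether 12, in which ring A has no free phenol. Friedel–Crafts acylation with 3-methylbut-2-enoyl chloride and AlCl3 in CH2Cl2 should acylate C8, cleave the C7 methyl ether ortho to the new ketone through the aluminium chelate, and let the freed phenol close onto the enone. This should give the 3,6-di-O-methyl ether of the des-formyl tetracycle F1. BBr3 in CH2Cl2 then removes the two remaining methyl ethers (a pyranone ring opened by the Lewis acid is expected to re-close on work-up), and the route is rejoined at 17.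

Step 7 (copper etherification). What may go wrong: slow activation of the electron-rich C–Br bond that is flanked by two ortho oxygens, so that intermolecular transesterification or hydrodebromination takes over. The fallback reverses the order of the two ring C bonds and makes the ether with ring A as the electrophile; it sets out from bromophenol 6 and ester 8.
- Phenol 6 is benzylated (BnBr, K2CO3, DMF) to 1-(benzyloxy)-2-bromo-3,4-dimethoxy-6-methylbenzene F2.
- Bromine–lithium exchange (n-BuLi, THF, −78 °C), B(OMe)3 and oxidation with H2O2/NaOH turn the bromide into 2-(benzyloxy)-5,6-dimethoxy-3-methylphenol F3.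
- Ester 8 is converted with (CF3SO2)2O and pyridine into methyl 4-methoxy-2-methyl-6-(trifluoromethylsulfonyloxy)benzoate F4.
- Palladium-catalysed aryl ether coupling of F3 with F4 (Pd(OAc)2, 2-di-tert-butylphosphino-2',4',6'-triisopropylbiphenyl, K3PO4, toluene, 100 °C), which is favoured by the ortho ester on the electrophile, should give methyl 2-[2-(benzyloxy)-5,6-dimethoxy-3-methylphenoxy]-4-methoxy-6-methylbenzoate F5.
- Saponification (KOH, DMSO–H2O, 90 °C) gives 2-[2-(benzyloxy)-5,6-dimethoxy-3-methylphenoxy]-4-methoxy-6-methylbenzoic acid F6.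
- Hydrogenolysis (H2, Pd/C, EtOAc) gives 2-(2-hydroxy-5,6-dimethoxy-3-methylphenoxy)-4-methoxy-6-methylbenzoic acid F7.
- Lactonisation with (CF3CO)2O in toluene closes ring C and rejoins the route at 12.

Step 10 (formylation). What may go wrong: poor site selectivity between C4 and C2 of ring A, or aminomethylation at the carbon next to the ketone. The fallback sets out from 17 and uses a removable blocking group; it relies on bromination taking the same C2 position that misdirected the formylation, so it answers a C2 preference and not an unselective mixture. One equivalent of NBS in CH2Cl2 at 0 °C should brominate C2, giving the 2-bromo derivative of the des-formyl tetracycle F8. The Duff reaction can then only take C4 and should give the 2-bromo-4-formyl compound F9. Palladium-catalysed hydrodebromination (Pd(PPh3)4, HCO2Na, DMF, 80 °C), which spares the hydrogen-bonded aldehyde, rejoins the route at 19.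

**Further compounds**
F1 | step 9 | 3,6-di-O-methyl ether of the des-formyl tetracycle 17 | Cc1cc(OC)cc2c1C(=O)Oc1c(C)c3C(=O)CC(C)(C)Oc3c(OC)c1O2
F2 | step 7 | 1-(benzyloxy)-2-bromo-3,4-dimethoxy-6-methylbenzene | Cc1cc(OC)c(OC)c(Br)c1OCc1ccccc1
F3 | step 7 | 2-(benzyloxy)-5,6-dimethoxy-3-methylphenol | Cc1cc(OC)c(OC)c(O)c1OCc1ccccc1
F4 | step 7 | methyl 4-methoxy-2-methyl-6-(trifluoromethylsulfonyloxy)benzoate | COC(=O)c1c(C)cc(OC)cc1OS(=O)(=O)C(F)(F)F
F5 | step 7 | methyl 2-[2-(benzyloxy)-5,6-dimethoxy-3-methylphenoxy]-4-methoxy-6-methylbenzoate | COC(=O)c1c(C)cc(OC)cc1Oc1c(OC)c(OC)cc(C)c1OCc1ccccc1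
F6 | step 7 | 2-[2-(benzyloxy)-5,6-dimethoxy-3-methylphenoxy]-4-methoxy-6-methylbenzoic acid | OC(=O)c1c(C)cc(OC)cc1Oc1c(OC)c(OC)cc(C)c1OCc1ccccc1
F7 | step 7 | 2-(2-hydroxy-5,6-dimethoxy-3-methylphenoxy)-4-methoxy-6-methylbenzoic acid | OC(=O)c1c(C)cc(OC)cc1Oc1c(OC)c(OC)cc(C)c1O
F8 | step 10 | 2-bromo derivative of the des-formyl tetracycle 17 | Cc1c(Br)c(O)cc2c1C(=O)Oc1c(C)c3C(=O)CC(C)(C)Oc3c(O)c1O2
F9 | step 10 | 2-bromo-4-formyl derivative of 17 | Cc1c(Br)c(O)c(C=O)c2c1C(=O)Oc1c(C)c3C(=O)CC(C)(C)Oc3c(O)c1O2
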